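Take the last reading of the flask followed so far, the dawn run, and divide the product made by the precatalyst charged.

| flask | substrate | precatalyst | remark | time |
|---|---|---|---|---|
| dawn | 0.12 M | 5 µM | the very flask that is asked about, followed so far |  |
| autumn | 0.080 M | 5 µM | run made earlier |  |
| flask | 0.12 M | 5.0 µM |  | 12 h |

| run | time / min | product / % | substrate / % |
|---|---|---|---|
| dawn | 40.0 | 3.1 | 96.2 |
| dawn | 120 | 9.8 | 90.2 |
| dawn | 180 | 13.7 | 86.7 |
| dawn | 300 | 17.8 | 82.1 |
| dawn | 480 | 19.8 | 79.4 |
| dawn | 600 | 21.7 | 79.0 |
| autumn | 2.00 | 0 | 99.6 |
| autumn | 6.00 | 0.3 | 99.8 |
| autumn | 12.0 | 0.9 | 99.5 |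
| autumn | 20.0 | 0.7 | 98.8 |
| autumn | 25.0 | 1.9 | 98.3 |
| autumn | 30.0 | 2.0 | 97.8 |

(standard deviation of a reading: 0.3 percentage points)

- north-west: at 12 h take out 90% of the product then present, then wait 4.0 h
- west: at 12 h add substrate, 50.0% of the amount charged, then wait 4.0 h
- east: change nothing and wait 4.0 h more
- south-west: at 12 h add precatalyst, 50.0% of the amount charged, then wait 4.0 h

- product taken out counts as made
- the analysis behind the earlier runs scatters by 0.3 percentage points, standard deviation
- additions bring no volume worth counting

- product, in percent of the substrate first charged, at 12 h
- which option adds most product ("none" when 2 percentage points or less is all one gets) (north-west / west / east / south-west / none)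
- product present, with what was taken out counted in, in percent of the substrate first charged, after east
- product present, with what was taken out counted in, in percent of the substrate first charged, after south-west

In the dawn run, product rose 6.7 percentage points from 40.0 min to 120 min but 1.9 points from 480 min to 600 min, while substrate still stood at 79.0%. The last reading gives 5210 product molecules per precatalyst charged; call this the turnover budget, the turnover number of this charge. These readings do not separate a dying catalyst from an equilibrium, but I commit to a dying catalyst. On that reckoning, I put product at 12 h a little above 21.7%, and I estimate the south-west dose at 11 points if it earns the same budget per precatalyst and spends it whole.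

The forecast gave 22% now, 22.5% after east, 28.5% after south-west and south-west as best, reasoning that “A sharp stop after a flat stretch, from a precatalyst at µM loading, leans towards death”.

The flask gives 21.9% at 12 h, 22.4% after east and 29.3% after south-west. Best is south-west, whose gain of 7.5 points is larger than any other option's and smaller than the 11 points estimated for a whole budget.

    precatalyst ⇌ enzyme (K = 1.30, k = 6.18 × 10⁻⁴ s⁻¹)
    substrate + complex → spent catalyst (k = 0.00318 L mol⁻¹ s⁻¹)
    substrate + enzyme ⇌ complex (K = 6.50 L mol⁻¹, k = 13900 L mol⁻¹ s⁻¹)
    complex ⇌ enzyme + product (K = 0.300 M, k = 1.97 s⁻¹)

At 12 h the flask holds 78.1% of its substrate charge free, and 96.8% of its catalyst charge as spent catalyst, while precatalyst, enzyme and complex together hold 3.24% of the catalyst charged. At the same budget, that share is worth an estimated 0.7 points more product. The budget belongs to this substrate amount: the neighbour flask with 0.48 M of substrate and the same precatalyst has spent catalyst at 100% and stands at 1.35% at 12 h, which is 1290 turnovers, fewer than the budget read from the dawn run. The asked flask has not quite come to rest: at 7200 min it stands at 22.6%, 0.70 points above its value at 12 h.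

The runs are calculated from invented constants; scatter was added.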